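Late in the south-west run the substrate had nearly stopped falling: 10.4 % at 2.50 h, 9.6 % at 4.00 h, a drop smaller than the scatter.

| flask | substrate | reagent | scavenger | remark | time |
|---|---|---|---|---|---|
| south-west | 20 mM | 2 equiv | 1 equiv | run made earlier |  |
| east | 20 mM | 2 equiv | 2.1 equiv | run made earlier |  |
| theta | 20 mM | 2.00 equiv | 1.50 equiv |  | 5.0 h |
| zeta | 20 mM | 2.00 equiv | 3.00 equiv |  | 5.0 h |

- south-west (time / h: substrate / %, triple product / %): 0.417: 27.8, 9.8; 1.33: 12.2, 27.5; 2.50: 10.4, 33.4; 4.00: 9.6, 34.0
- east (time / h: substrate / %, triple product / %): 0.417: 25.3, 9.5; 1.33: 10.2, 28.7; 2.50: 8.6, 34.1; 4.00: 8.0, 34.4

(each reading ± 1 percentage point)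

- a species is counted by the substrate in it: one idle adduct B counts as two
- amounts and yields of triple product count idle adduct B too
- amounts and yields of released group count idle adduct A too
- the numbers in the tables scatter by 1 percentage point (one standard deviation)
- steps that have been proposed: substrate + triple product <-> idle adduct B; reagent + double product -> triple product + released group; reagent + triple product -> over-reaction product; substrate + reagent -> first product + released group; reagent + released group <-> idle adduct A; reagent + first product -> double product + released group; scavenger + released group -> scavenged by-product
- what has gone from substrate into another species counts as reacted, even if it can come back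
- in an amount of triple product, one idle adduct B counts as one triple product

- part of the substrate that has reacted at the end, theta
- part of the substrate that has reacted at the end, zeta
- what raising the equivalents of scavenger from its lowest to its highest value here does to the part of the substrate that has reacted (changes below 5 percentage points count as none) (it rises / no change / it falls)

My bench rule was to take the plateau as the end value. East ended at 8.0 %. That is a gap of 1.6 percentage points between two single readings, each scattering by 1 point, so I took no scavenger effect from it, and the gap was less than the margin. Zeta's charge lies beyond east, so carrying this to zeta was a judgement.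

The rule needs a border. The proposed steps that consume substrate and its products each join two partners. So, with equivalents held, percent per hour goes with c(substrate). I therefore defined the reach, the product c(substrate)·t over that product at the start of the south-west plateau:

reach = 20 mM × 5.0 h / (20 mM × 2.50 h) = 2.00 for theta and for zeta

Below 1, there is no plateau to read; the run must be read at reach × 2.50 h. Theta and zeta stood beyond the border, so I expected both to sit on the plateau, with 8.0 % to 9.6 % left and no change.

The forecast gave 91.2 % for theta, 92.8 % for zeta and no change, saying “Doubling the scavenger from 1 to 2.1 equiv barely matters”.

The flasks gave 92.0 % for theta, 92.1 % for zeta and no change, a change of 0.036 points.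

    substrate + triple product ⇌ idle adduct B, settled at all times (K = 97.0 M⁻¹)
    reagent + double product → triple product + released group (k = 84.0 M⁻¹ h⁻¹)
    reagent + triple product → over-reaction product (k = 4.80 M⁻¹ h⁻¹)
    substrate + reagent → first product + released group (k = 140 M⁻¹ h⁻¹)
    reagent + released group ⇌ idle adduct A, settled at all times (K = 27.0 M⁻¹)
    reagent + first product → double product + released group (k = 200 M⁻¹ h⁻¹)
    scavenger + released group → scavenged by-product (k = 72.0 M⁻¹ h⁻¹)

At its reach of 2.00, theta had 92.0 % reacted, and at ten times the time it had 92.1 %. In zeta, reagent was the limiting reagent, with 0.058 % of its charge left. The neighbouring flask is theta with 5.0 mM of substrate, so its reach is 0.500, half of the border value and below it. That points to 75.0 min on the south-west clock, where the nearest reading, at 1.33 h, showed 12.2 % substrate. The neighbouring flask ended with 7.2 % of its reagent unspent and 12.4 % of its substrate left.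

The data are calculated from invented constants; the scatter is artificial.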